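## Retrosynthetic overview

1. Manniflavanone is a taxifolin unit (2R,3R, from the chiral pool) joined through its C8 to C3'' of a 2''R,3''S-trans-flavanone. Last step: hydrogenolysis of seven benzyl ethers.
2. **Key disconnection (proposed new step):** the C2''–aryl bond of the flavanone. It comes from Rh/chiral-diphosphine 1,4-addition of ArB(OH)2 to a 3-(taxifolin-8-yl)chromone. The ligand sets C2'' and epimerisation of the acidic C3''–H then gives the trans isomer.
3. The 3-arylchromone comes from Suzuki coupling of a taxifolin C8-boronate with a 3-iodochromone. The chromone pyranone ring is formed from phloroacetophenone by the enaminone/I2 route.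
4. Ring order: taxifolin's dihydropyranone ring (unit A) is already in the starting material. The chromone ring of unit B is formed next, then the C3''–C8 bond, and finally the C2'' stereocentre when the chromone C2=C3 is saturated.

Assumptions:
- Taxifolin's (2R,3R) configuration matches unit A of the target.
- NIS iodinates the 7-OBn/5-OH taxifolin at C8 preferentially, with the minor C6 isomer removed by chromatography.
- The ligand enantiomer is assumed by analogy to Hayashi's Rh/(S)-BINAP cyclohexenone addition; (R)-BINAP is assumed to give 2''R, and if 2''S is observed the enantiomeric ligand is used.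
- The free 5-OH and 3-OH of unit A are carried through unprotected.

## Route

**Step 1**
Reactants: 1, (2R,3R)-taxifolin (commercial)
Product: 2, (2R,3R)-7,3',4'-tri-O-benzyltaxifolin (5-OH and 3-OH free)
Conditions: BnBr (3.2 equiv), K2CO3, DMF, rt
Reagents that add atoms: benzyl bromide, BrCc1ccccc1
Why: Williamson etherification at the three non-chelated phenols. The H-bonded 5-OH and the aliphatic 3-OH are not alkylated by K2CO3. C2 and C3 are untouched and the mild base keeps the trans relationship.

**Step 2**
Reactants: 2
Product: 3, (2R,3R)-8-iodo-7,3',4'-tri-O-benzyltaxifolin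
Conditions: NIS (1.05 equiv), MeCN, 0 °C to rt, dark
Reagents that add atoms: N-iodosuccinimide, O=C1CCC(=O)N1I
Why: Electrophilic aromatic iodination of the most nucleophilic A-ring position, flanked by 7-OBn and the ring oxygen. The stereocentres are not involved.

**Step 3**
Reactants: 3
Product: 4, the 8-Bpin analogue of 3 (pinacol boronate at C8)
Conditions: B2pin2, Pd(OAc)2/SPhos, KOAc, dioxane, 80 °C
Reagents that add atoms: bis(pinacolato)diboron, CC1(C)OB(OC1(C)C)B1OC(C)(C)C(C)(C)O1
Why: Miyaura borylation. The weak base KOAc leaves the free OH groups and the dihydroflavonol stereocentres intact.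

**Step 4**
Reactants: 5, 2',4',6'-trihydroxyacetophenone (commercial)
Product: 6, 1-[4,6-bis(benzyloxy)-2-hydroxyphenyl]ethanone
Conditions: BnBr (2.1 equiv), K2CO3, acetone, reflux
Reagents that add atoms: benzyl bromide, BrCc1ccccc1
Why: Selective Williamson etherification of the two non-chelated hydroxyls. The 2'-OH is locked by H-bonding to the carbonyl.

**Step 5**
Reactants: 6
Product: 7, (E)-1-[4,6-bis(benzyloxy)-2-hydroxyphenyl]-3-(dimethylamino)prop-2-en-1-one
Conditions: DMF-DMA, toluene, 110 °C
Reagents that add atoms: N,N-dimethylformamide dimethyl acetal, CN(C)C(OC)OC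
Why: Enaminone formation by condensation of the acetyl CH3 with the acetal.

**Step 6**
Reactants: 7
Product: 8, 5,7-bis(benzyloxy)-3-iodo-4H-chromen-4-one
Conditions: I2 (1.2 equiv), CHCl3, rt
Reagents that add atoms: iodine, II
Why: Iodine-mediated enaminone cyclisation (Gammill 3-iodochromone synthesis). The phenol attacks the iodinated enaminone and dimethylamine is lost.

**Step 7**
Reactants: 9, 4-bromobenzene-1,2-diol (4-bromocatechol, commercial)
Product: 10, 4-bromo-1,2-bis(benzyloxy)benzene
Conditions: BnBr (2.2 equiv), K2CO3, acetone, reflux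
Reagents that add atoms: benzyl bromide, BrCc1ccccc1
Why: Williamson bis-etherification.

**Step 8**
Reactants: 10
Product: 11, [3,4-bis(benzyloxy)phenyl]boronic acid
Conditions: n-BuLi, THF, −78 °C; then B(OiPr)3; then 1 M HCl
Reagents that add atoms: triisopropyl borate, CC(C)OB(OC(C)C)OC(C)C (n-BuLi leaves no atoms in the product)
Why: Bromine–lithium exchange, borylation and hydrolysis to the arylboronic acid.

**Step 9**
Reactants: 4 (8-Bpin taxifolin derivative) and 8 (3-iodochromone)
Product: 12, 3-[taxifolin-8-yl]-5,7-bis(benzyloxy)chromone, with the unit A core (2R,3R) retained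
Conditions: XPhos Pd G3 (5 mol%), K3PO4, dioxane/H2O 20:1, 50 °C
Reagents that add atoms: none
Why: Suzuki–Miyaura coupling (the standard isoflavone-type coupling) between a hindered 2,6-dioxygenated arylboronate and 3-iodochromone. The bulky biaryl precatalyst works at 50 °C, so the dihydroflavonol does not epimerise or ring-open.

**Step 10**
Reactants: 12 and 11 (3.0 equiv)
Product: 13, protected manniflavanone (2''R,3''S, 2'',3''-trans; unit A 2R,3R)
Conditions: Rh(acac)(C2H4)2 (5 mol%), (R)-BINAP (6 mol%), dioxane/H2O 10:1, 60 °C; then Et3N (1 equiv), rt, 2 h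
Reagents that add atoms: none beyond the numbered reactants (water supplies H)
Why: Proposed new method: Hayashi–Miyaura Rh-catalysed 1,4-arylation, applied to a 3-aryl (isoflavone-type) chromone acceptor carrying a hindered 2,4,6-trioxygenated aryl group and a free chiral dihydroflavonol, in order to form the 2,3-diarylchromanone. Mechanism: transmetalation from ArB(OH)2 to Rh–OH gives Ar–Rh(I)/(R)-BINAP. Ar–Rh inserts into chromone C2=C3, with the ligand controlling the face at C2 (the β-carbon next to O1). The Rh-oxa-π-allyl enolate is hydrolysed by water. The doubly activated C3''–H then epimerises under mild Et3N to the diequatorial 2,3-trans isomer, so C3'' follows C2''. The closest known reaction is Rh-catalysed asymmetric arylation of chromones and enones. Unit A is 8 bonds away from the reacting centre and its stereocentres are unaffected by these near-neutral conditions.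

**Step 11**
Reactants: 13
Product: 14, manniflavanone
Conditions: H2 (1 atm), Pd(OH)2/C, THF/MeOH 1:1, rt
Reagents that add atoms: none (H2 adds only hydrogen)
Why: Hydrogenolysis of all seven aryl benzyl ethers. The ketones, the 3-OH and the C2–O bonds survive the short neutral reaction, and no stereocentre is touched. The 5''-O-benzyl group is removed only at this last step, which avoids the easy racemisation of 5-hydroxyflavanones.

## Compound list

| No. | Name | SMILES | Role |
|---|---|---|---|
| 1 | (2R,3R)-Taxifolin | O=C1c2c(O)cc(O)cc2O[C@H](c2ccc(O)c(O)c2)[C@H]1O | starting material |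
| 2 | (2R,3R)-7,3',4'-Tri-O-benzyltaxifolin | O=C1c2c(O)cc(OCc3ccccc3)cc2O[C@H](c2ccc(OCc3ccccc3)c(OCc3ccccc3)c2)[C@H]1O | intermediate |
| 3 | (2R,3R)-8-Iodo-7,3',4'-tri-O-benzyltaxifolin | O=C1c2c(O)cc(OCc3ccccc3)c(I)c2O[C@H](c2ccc(OCc3ccccc3)c(OCc3ccccc3)c2)[C@H]1O | intermediate |
| 4 | 8-Bpin analogue of 3 | O=C1c2c(O)cc(OCc3ccccc3)c(B3OC(C)(C)C(C)(C)O3)c2O[C@H](c2ccc(OCc3ccccc3)c(OCc3ccccc3)c2)[C@H]1O | intermediate |
| 5 | 2',4',6'-Trihydroxyacetophenone | CC(=O)c1c(O)cc(O)cc1O | starting material |
| 6 | 1-[4,6-Bis(benzyloxy)-2-hydroxyphenyl]ethanone | CC(=O)c1c(O)cc(OCc2ccccc2)cc1OCc1ccccc1 | intermediate |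
| 7 | (E)-Enaminone from 6 | CN(C)/C=C/C(=O)c1c(O)cc(OCc2ccccc2)cc1OCc1ccccc1 | intermediate |
| 8 | 5,7-Bis(benzyloxy)-3-iodochromone | O=c1c(I)coc2cc(OCc3ccccc3)cc(OCc3ccccc3)c12 | intermediate |
| 9 | 4-Bromocatechol | Oc1ccc(Br)cc1O | starting material |
| 10 | 4-Bromo-1,2-bis(benzyloxy)benzene | Brc1ccc(OCc2ccccc2)c(OCc2ccccc2)c1 | intermediate |
| 11 | [3,4-Bis(benzyloxy)phenyl]boronic acid | OB(O)c1ccc(OCc2ccccc2)c(OCc2ccccc2)c1 | intermediate |
| 12 | 3-(Taxifolin-8-yl)chromone (Suzuki product) | O=C1c2c(O)cc(OCc3ccccc3)c(-c3coc4cc(OCc5ccccc5)cc(OCc5ccccc5)c4c3=O)c2O[C@H](c2ccc(OCc3ccccc3)c(OCc3ccccc3)c2)[C@H]1O | intermediate |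
| 13 | Heptabenzyl manniflavanone | O=C1c2c(O)cc(OCc3ccccc3)c([C@@H]3C(=O)c4c(OCc5ccccc5)cc(OCc5ccccc5)cc4O[C@H]3c3ccc(OCc5ccccc5)c(OCc5ccccc5)c3)c2O[C@H](c2ccc(OCc3ccccc3)c(OCc3ccccc3)c2)[C@H]1O | intermediate |
| 14 | Manniflavanone | O=C1c2c(O)cc(O)c([C@@H]3C(=O)c4c(O)cc(O)cc4O[C@H]3c3ccc(O)c(O)c3)c2O[C@H](c2ccc(O)c(O)c2)[C@H]1O | target |

## Summary

Total steps: 11. Longest linear sequence: 6 (1 → 2 → 3 → 4 → 12 → 13 → 14, i.e. steps 1, 2, 3, 9, 10, 11).

Three steps most likely to fail:

1. **Step 10, Rh-catalysed asymmetric 1,4-arylation (the proposed new step).** The hindered 3-aryl acceptor may be unreactive, or C2'' may racemise by chromanone ring-opening.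
   - Fallback: use known chemistry with racemic or achiral ligands. Run the Rh or Pd 1,4-arylation with rac-BINAP or dppe, epimerise C3'', and separate the two C2''-epimeric diastereomers (the molecule already contains unit A's stereocentres) by preparative HPLC. This replaces asymmetric catalysis with resolution.
2. **Step 2, C8-selective iodination.** A C6/C8 mixture or iodination of the catechol-ether ring is possible.
   - Fallback: build a regio-defined unit A de novo. Take 3-iodophloroacetophenone (a single mono-iodide by symmetry) and benzylate the 4',6'-OH groups, leaving the 2'-OH next to iodine. Run Claisen–Schmidt condensation with 3,4-bis(benzyloxy)benzaldehyde, then Algar–Flynn–Oyamada cyclisation to racemic trans-8-iododihydroflavonol. Resolve by chiral HPLC to (2R,3R) and rejoin at step 3 (5-OBn in place of 5-OH is removed in step 11).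
3. **Steps 3 and 9, hindered borylation and Suzuki coupling.** Protodeboronation or deiodination of the di-ortho-oxygenated arene, or base-induced epimerisation of the free 3-OH dihydroflavonol, may occur.
   - Fallback: reverse the polarity of the coupling. Convert 3-iodochromone 8 to the 3-(tributylstannyl)chromone with (Me3Sn)2 or Bu3SnSnBu3/Pd, and couple it directly with iodide 3 by Stille–Liebeskind coupling (Pd/CuI). This avoids the aryl boronate entirely.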